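Late in the runs, at 8.00 min, J (a species formed on the way from the substrate G to the product E) stood at 11.7% of the G charged in theta and at 37.0% in delta. These two flasks had the same G and the same reagent L, but held 10 mM and 42 mM of the further reagent Q.

| flask | G | L | Q | remark | time |
|---|---|---|---|---|---|
| zeta | 20 mM | 21 mM | 21 mM | run made earlier |  |
| theta | 20 mM | 21 mM | 10 mM | run made earlier |  |
| delta | 20 mM | 21 mM | 42 mM | run made earlier |  |
| eta | 20 mM | 32 mM | 21 mM | run made earlier |  |
| winter | 20 mM | 21.0 mM | 21.0 mM | everything together in a closed stirred flask, run for 8.0 min | 8.0 min |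
| summer | 20 mM | 21.0 mM | 21.0 mM | a single well-mixed tank run continuously and read at steady state, 8.0 min in it on average |  |
| dusk | 20 mM (fed, over 8.00 min) | 21.0 mM | 21.0 mM | all but G at the start; G goes in evenly over 8.00 min, the run ends at 8.0 min | 8.0 min |
| midnight | 20 mM | 21.0 mM | 21.0 mM | one stirred flow tank at steady state, fed with the mixture as stated, mean residence time 24.0 min |  |

| run | time / min | J / % | E / % |
|---|---|---|---|
| zeta | 0.667 | 3.0 | 0 |
| zeta | 1.33 | 7.7 | 0 |
| zeta | 3.00 | 12.9 | 0.2 |
| zeta | 8.00 | 21.9 | 0.6 |
| theta | 0.667 | 0.4 | 0 |
| theta | 1.33 | 4.2 | 0 |
| theta | 3.00 | 7.5 | 0.3 |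
| theta | 8.00 | 11.7 | 0.1 |
| delta | 1.00 | 9.9 | 0 |
| delta | 3.00 | 24.2 | 0.2 |
| delta | 5.00 | 31.7 | 1.7 |
| delta | 8.00 | 37.0 | 3.5 |
| eta | 1.00 | 5.1 | 0.4 |
| eta | 3.00 | 11.0 | 0.2 |
| eta | 5.00 | 16.0 | 1.4 |
| eta | 8.00 | 17.9 | 1.4 |

(scatter of a reading: 0.5 percentage points)

* the set-up with the highest amount of J at the outlet or at the end, in percent of the G put in ("none" if the first two lie within 2 percentage points) (winter / summer / dusk / midnight / none)
* amount of J at the outlet or at the end, in percent of the G put in, winter
* amount of J at the outlet or at the end, in percent of the G put in, summer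
* amount of J at the outlet or at the end, in percent of the G put in, dusk
* amount of J at the outlet or at the end, in percent of the G put in, midnight

- the stated concentrations are those of everything mixed, before any reaction; amounts are the same in each set-up
- the numbers in the tables scatter by 0.5 percentage points (one standard deviation)
- the feed brings no volume worth counting
- the earlier runs were made in a closed, stirred flask

I worked in common logarithms to see which given number had to be known well, taking J as a power of each in turn. For time, zeta between 3.00 min and 8.00 min gave a slope of 0.540, so I reckoned a factor of 1.45 on J for a doubled time. For L, zeta against eta gave −0.479, so I reckoned a factor of 0.717 on J for a doubled L. G stood at 20 mM in all four runs and gave no slope.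

For Q, theta to delta spans 0.500 decades of J over 0.623 decades of Q. That makes n = 0.802, the apparent reaction order of J in Q, meaning the slope of log J against log Q with L and time held. This slope is steeper than the other two I could read, so of these the Q charge had to be known best.

Then the number: winter has the charges and closed flask of zeta, so I took 21.9% for winter, with a scatter of 0.5 percentage points. Midnight's 24.0 min lies beyond the readings, so I gave it no number.

The forecast gave winter 21.7%, summer 16.1%, dusk 13.7% and midnight 20.2%, with best none, because “Winter and midnight lie within 2 points”.

    G + E → X (k = 0.459 /M/s)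
    G + Q → J (k = 0.0465 /M/s)
    Q + L → Z (k = 0.0955 /M/s)
    J + Z → E (k = 0.0530 /M/s)

The flask gave winter 21.6%, summer 16.0%, dusk 11.1% and midnight 16.7%, so the best was winter. The forecast's midnight stood 3.5 points above the flask's, and winter led midnight by 4.9 points, against a margin of 2 points. Carried to 27.0 mM of Q in winter, n gave a rise of 4.8 points, where the flask moved 5 points. For a neighbouring flask, like winter but with 84 mM of Q, n gave 65.8% of J. That neighbouring flask gave 56.1%, with 22.1% of its G left.

Readings and results are simulated from invented constants, and the scatter is random.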